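At early times in the east run, ring is made with little yet to consume it, so the first reading over the mean [substrate] of that stretch gives a specific making rate of 0.0145 /min. Later in that run ring stands level within the scatter, at about 12.3%, while substrate averages 61.7%. I read this as a quasi-steady state, with ring lost as fast as it is made. That gives the ring half-life, the time in which everything consuming ring would halve it with the making stopped: 9.52 min at 110 °C. The same balance gives a ceiling for ring at that temperature, making rate times lifetime, of 19.9%.

| flask | substrate | temperature | remark | time |
|---|---|---|---|---|
| north-east | 30 mM | 80 °C | run made earlier |  |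
| east | 68 mM | 110 °C | run made earlier |  |
| winter | 45 mM | 85 °C |  | 50 min |
| summer | 45 mM | 110 °C |  | 50 min |
| spring | 45 mM | 135 °C |  | 50 min |

| run | time / min | ring / % | substrate / % |
|---|---|---|---|
| north-east | 12.0 | 1.7 | 98.8 |
| north-east | 25.0 | 1.9 | 93.8 |
| north-east | 40.0 | 3.8 | 92.2 |
| north-east | 50.0 | 5.3 | 89.4 |
| east | 4.00 | 5.3 | 82.5 |
| east | 8.00 | 11.8 | 71.8 |
| east | 12.0 | 11.7 | 59.4 |
| east | 15.0 | 13.4 | 53.8 |

(readings scatter by 1 percentage point)



* the flask with the highest amount of ring, in percent of the substrate charged ("all alike" if they lie within 1.5 percentage points) (winter / summer / spring / all alike)
* final ring, as a percentage of the substrate charged, in winter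
* final ring, as a percentage of the substrate charged, in summer
* final ring, as a percentage of the substrate charged, in spring

You must now decide which flask to charge, so count ring half-lives in 50 min. For temperature you hold only substrate loss, with 0.00224 /min in the north-east run and 0.0413 /min in the east run. The charges differ too, so this is rough. Spread evenly, and assumed to hold for ring as well, it gives a factor of 11.3 between neighbouring flasks.

In winter the ring half-life is 108 min, longer than the time, so ring simply accumulates, to a little under 6.42%. In summer 50 min holds 5.25 half-lives, so on my balance ring should follow the substrate still present, at the ceiling times substrate's share, and not stand at the ceiling itself. At the east run's rate substrate is down to 12.7%, so I expect ring near 2.53%, though that rate was read at 68 mM and not at 45 mM. In spring the ring half-life is 0.839 min, far shorter than the time, and substrate's is about 1.49 min, so I expect ring close to zero at the end. My reckoned ring is higher in winter than in summer, so my decision is to charge winter and not to hold a spring flask to the end.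

The forecast picks summer where I pick winter, with 7% in winter and 27% in summer, which is above my ceiling. For spring it gives 18%, where I expect close to zero, “given poorer selectivity and ring degradation”.

The flask gives summer: 4.88% in winter, 15.7% in summer and 0.591% in spring.

    substrate → ring (k = 0.0191 /min, Ea = 122 kJ/mol)
    2 substrate → open dimer (k = 0.183 /M/min, Ea = 77.0 kJ/mol)
    substrate + ring → side product (k = 0.520 /M/min, Ea = 60.0 kJ/mol)
    ring → over-reaction product (k = 0.0251 /min, Ea = 122 kJ/mol)
    ring ⇌ isomer of the product (K = 1.20, k = 0.00832 /min, Ea = 119 kJ/mol, ΔH = 12.0 kJ/mol)
    (constants at 110 °C)

In summer, substrate fell from 43.7% at 25.0 min to 21.6% at 50.0 min while the reaction of ring to over-reaction product took that product from 7.74% to 18.5%, and ring, with 9.52 min as its reckoned half-life, slipped from 17.6% to 15.7%, below the ceiling of 19.9% but above the 2.53% I had reckoned. The spring flask read at 12 min still held 6.02% substrate and 8.68% ring, but by 50.0 min substrate stood at 0%, the reaction of ring to over-reaction product had a half-life of 2.6 min, short against 50 min, that product had reached 72.6%, and ring stood at 0.591%.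

The runs are calculated with made-up constants; the scatter is artificial.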